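**Retrosynthetic overview**

1. Core numbering: C1(OH), C2(H)Ar, O3, C4H2, C5(H), C6(H)Ar, O7, C8H2 (Ar = 3,4-dimethoxyphenyl); ring A = C1-C2-O3-C4-C5 and ring B = C1-C5-C6-O7-C8. The strategy rests on the trans junction C1–C5 (C1–OH anti to C5–H), which reversible benzylic C–O closures cannot deliver, and on C8 being a plain CH2 next to the C1 carbinol, so that C1–O and C8 can be stored together as a spiro-oxirane on ring A.
2. The last disconnection is O7–C8, so ring B is closed last. Only the achiral C8 methylene is substituted: the oxirane is passed on through its iodohydrin so that the C6 alkoxide can displace collinearly, and C1–OH is released.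
3. Ring A is closed first at O3–C2, by rear-side attack of C4–OH on a C1–C2 aryl epoxide. The epoxide comes from Sharpless epoxidation of an (E)-allylic alcohol, which sets C1 and then C2 by inversion.
4. C5–C6 comes from an Evans syn aldol on an arylidenesuccinyl imide and C1=C2 from a Stobbe condensation. Veratraldehyde supplies C2 and C6; dimethyl succinate supplies C8, C1, C5 and C4.

Key step: step 11

Remark (reading of the target): the SMILES is taken literally. It encodes a trans-fused 3,7-dioxabicyclo[3.3.0]octan-1-ol of configuration (1S,2R,5S,6R), with C2–aryl cis to C1–OH and C6–aryl cis to C5–H.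
Remark (closing step): a bare alkoxide cannot open the spiro-oxirane, for the stereoelectronic reason given at step 11. The iodide shuttle is therefore part of the design.

**Step 1**
Reactants: 1 3,4-dimethoxybenzaldehyde; 2 dimethyl succinate
Product: 3 (E)-4-(3,4-dimethoxyphenyl)-3-(methoxycarbonyl)but-3-enoic acid (aryl cis to CH2CO2H)
Conditions: NaOMe (1.5 equiv), MeOH, reflux; then aq. HCl
Reagents that add atoms: none
Why: Stobbe condensation, in which the succinate enolate adds to the aldehyde, the aldolate lactonises to a paraconic ester and E1cB opening gives the half-ester, the (E)-alkene being favoured because it keeps the aryl group away from the ester on C1.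

**Step 2**
Reactants: 3 Stobbe half-ester; 4 (R)-4-benzyl-2-oxazolidinone
Product: 6 methyl (E)-2-{2-[(R)-4-benzyl-2-oxooxazolidin-3-yl]-2-oxoethyl}-3-(3,4-dimethoxyphenyl)acrylate, via mixed pivalic anhydride 5 (not isolated)
Conditions: tBuCOCl, Et3N, THF, −20 °C; then LiCl, 4, −20 °C → rt
Reagents that add atoms: none
Why: Mixed-anhydride N-acylation of the oxazolidinone under soft LiCl/Et3N activation, preferred to the lithiated auxiliary so that the acidic allylic CH2 meets no strong base, with attack at the less hindered carbonyl of 5.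

**Step 3**
Reactants: 6 N-acyl oxazolidinone; 1 3,4-dimethoxybenzaldehyde
Product: 9 syn aldol adduct (C5 R; C6 R; alkene E), via Z-boron dienolate 7 (not isolated), via boron aldolate 8 (not isolated)
Conditions: Bu2BOTf, iPr2NEt, CH2Cl2, −78 → 0 °C; 1, −78 → 0 °C; pH 7 buffer, MeOH, H2O2, 0 °C
Reagents that add atoms: none
Why: Evans syn aldol, in which soft enolisation gives the Z(O)-boron dienolate, which reacts at its alpha carbon C5 through a closed Zimmerman–Traxler chair on the face remote from the benzyl group of the (R)-auxiliary and so sets C5 and C6 syn, both R.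

**Step 4**
Reactants: 9 syn aldol adduct
Product: 10 C6-O-tert-butyldimethylsilyl ether of 9
Conditions: TBSOTf, 2,6-lutidine, CH2Cl2, −78 → 0 °C
Reagents that add atoms: tert-butyldimethylsilyl triflate, CC(C)(C)[Si](C)(C)OS(=O)(=O)C(F)(F)F
Why: Silylation of the secondary benzylic alcohol with a silyl triflate and a non-nucleophilic base is fast in the cold and forestalls retro-aldol cleavage and lactonisation onto the C8 ester.

**Step 5**
Reactants: 10 silylated aldol adduct
Product: 11 methyl (E)-ester bearing C4H2OH: MeO2C(C8)–C1(=C2H–Ar)–C5H(C4H2OH)–C6H(OTBS)Ar (C5 S; C6 R)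
Conditions: LiBH4, MeOH (1 equiv to LiBH4), THF, 0 °C
Reagents that add atoms: none
Why: Reductive cleavage of the N-acyl oxazolidinone, whose imide carbonyl is more electrophilic than the hindered conjugated ester, leaves C5 untouched (the descriptor changes by priority only), and any over-reduction or lactonisation converges on 12 in the next step.

**Step 6**
Reactants: 11 hydroxy ester
Product: 12 (E)-allylic alcohol diol: HOC8H2–C1(=C2H–Ar)–C5H(C4H2OH)–C6H(OTBS)Ar (C5 S; C6 R; aryl trans to C8)
Conditions: iBu2AlH (4 equiv), CH2Cl2, −78 → 0 °C; aq. potassium sodium tartrate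
Reagents that add atoms: none
Why: 1,2-Reduction of the conjugated ester with iBu2AlH gives the allylic alcohol without touching the alkene geometry or the silyl ether.

**Step 7**
Reactants: 12 (E)-allylic alcohol diol
Product: 14 (2R,3S,4S)-4-[(R)-(tert-butyldimethylsilyloxy)(3,4-dimethoxyphenyl)methyl]-2-(3,4-dimethoxyphenyl)-3-(hydroxymethyl)tetrahydrofuran-3-ol (ring A; aryl/C1–OH/C6 arm all cis; C8H2OH on the other face), via C1–C2 epoxy alcohol 13 (not isolated)
Conditions: Ti(OiPr)4 (1.1 equiv), L-(+)-diethyl tartrate (1.3 equiv), tBuOOH (2 equiv), 4 Å MS, CH2Cl2, −25 °C; then 0 °C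
Reagents that add atoms: tert-butyl hydroperoxide, CC(C)(C)OO
Why: Katsuki–Sharpless epoxidation with the L-(+)-tartrate delivers oxygen to the alkene face that gives the (2S,3S)-epoxy alcohol (C1 S), a face also left open by allylic 1,3-strain that turns the C6 arm away, and the titanium-bound electron-rich aryl epoxide is then opened at benzylic C2 from the rear by C4–OH (C3-selective opening of a 2,3-epoxy alcohol, 5-endo with both oxirane carbons ending in ring A), which inverts C2 to R and forms O3–C2.

**Step 8**
Reactants: 14 ring A diol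
Product: 15 C8 p-toluenesulfonate of 14 (C1–OH free)
Conditions: TsCl, Et3N, DMAP (cat.), CH2Cl2, 0 °C → rt
Reagents that add atoms: p-toluenesulfonyl chloride, Cc1ccc(cc1)S(=O)(=O)Cl
Why: Selective sulfonylation of the primary hydroxyl, since the crowded tertiary C1–OH is inert under these conditions.

**Step 9**
Reactants: 15 tosylate
Product: 16 (3S,4R,7S)-7-[(R)-(tert-butyldimethylsilyloxy)(3,4-dimethoxyphenyl)methyl]-4-(3,4-dimethoxyphenyl)-1,5-dioxaspiro[2.4]heptane (oxirane O cis and C8 trans to the C6 arm)
Conditions: K2CO3, MeOH, 0 °C → rt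
Reagents that add atoms: none
Why: Intramolecular Williamson (3-exo-tet) closure of the C1 alkoxide on C8 breaks no bond at C1, so C1 keeps its configuration.

**Step 10**
Reactants: 16 spiro-epoxide silyl ether
Product: 17 (R)-(3,4-dimethoxyphenyl)[(3S,4R,7S)-4-(3,4-dimethoxyphenyl)-1,5-dioxaspiro[2.4]heptan-7-yl]methanol
Conditions: Bu4NF, AcOH (1:1), THF, 0 °C → rt
Reagents that add atoms: none
Why: Buffered fluoride desilylation exposes C6–OH without free acid or alkoxide, and the oxirane should survive because the C6 oxygen cannot reach the rear of either oxirane C–O bond.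

**Step 11**
Reactants: 17 spiro-epoxy alcohol
Product: 19 (1S,2R,5S,6R)-2,6-bis(3,4-dimethoxyphenyl)-3,7-dioxabicyclo[3.3.0]octan-1-ol (trans-fused; target), via C8 iodohydrin 18 (not isolated)
Conditions: LiI (1.5 equiv), Li2CO3 (solid buffer), THF (0.005 M), 50 °C, Ar, dark
Reagents that add atoms: none
Why: Proposed new method: direct attack of the C6 oxygen on the oxirane is ruled out, because in 17 that oxygen lies on the face of ring A that also holds the oxirane oxygen and could meet C8 only from the front of the C8–O bond (in 19 the C1–O bond is pseudoaxial on ring B and gauche to C8–O7, not anti as an epoxide opening demands), so iodide serves as a shuttle: helped by Li+ and by the C6–OH to oxirane hydrogen bond it opens the ring at the unhindered C8 from the free face to give 18, the proton passes from C6–OH to the more basic C1 alkoxide, and after rotation about C1–C8 the C6 alkoxide expels iodide collinearly and returns LiI. The closest known reaction types are the iodide-catalysed Heine isomerisation of N-acylaziridines to oxazolines, halide-catalysed epoxide isomerisations that run through halohydrin alkoxides, and the SN2 closure of trans-1,2-disubstituted cyclopentane sulfonates to trans-fused 3-heterobicyclo[3.3.0]octanes. Ring B (C1, C5, C6, O7, C8) closes by a genuine 5-exo-tet Williamson displacement that forms O7–C8, ring A being a spectator. No stereocentre is created or touched since both substitutions occur at the C8 methylene, so the trans junction is fixed by the C1 and C5 configurations already present, which hold C8 anti to the C6 arm. The step needs attack at C8 and not C1, forward closure in preference to return to 17, and no ionisation at C2 or C6: C1 is quaternary and its rear is out of reach, return to the oxirane is reversible under iodide whereas ether formation is not because oxirane strain exceeds that of the trans-fused bicycle, and the medium stays non-acidic. High dilution guards against intermolecular epoxide opening.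

**Compound list**

1 | 3,4-dimethoxybenzaldehyde | COc1ccc(C=O)cc1OC | starting material
2 | dimethyl succinate | COC(=O)CCC(=O)OC | starting material
3 | (E)-4-(3,4-dimethoxyphenyl)-3-(methoxycarbonyl)but-3-enoic acid | COC(=O)/C(CC(=O)O)=C/c1ccc(OC)c(OC)c1 | intermediate
4 | (R)-4-benzyl-2-oxazolidinone | O=C1N[C@H](Cc2ccccc2)CO1 | starting material
5 | mixed pivalic anhydride of 3 (not isolated) | COC(=O)/C(CC(=O)OC(=O)C(C)(C)C)=C/c1ccc(OC)c(OC)c1 | intermediate
6 | methyl (E)-2-{2-[(R)-4-benzyl-2-oxooxazolidin-3-yl]-2-oxoethyl}-3-(3,4-dimethoxyphenyl)acrylate | COC(=O)/C(CC(=O)N1[C@H](Cc2ccccc2)COC1=O)=C/c1ccc(OC)c(OC)c1 | intermediate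
7 | Z(O)-dibutylboron dienolate of 6 (not isolated) | COC(=O)/C(=C/c1ccc(OC)c(OC)c1)/C=C(\OB(CCCC)CCCC)N1[C@H](Cc2ccccc2)COC1=O | intermediate
8 | dibutylboron aldolate (not isolated) | COC(=O)/C(=C/c1ccc(OC)c(OC)c1)[C@H]([C@@H](OB(CCCC)CCCC)c1ccc(OC)c(OC)c1)C(=O)N1[C@H](Cc2ccccc2)COC1=O | intermediate
9 | syn aldol adduct (C5 R, C6 R) | COC(=O)/C(=C/c1ccc(OC)c(OC)c1)[C@H]([C@@H](O)c1ccc(OC)c(OC)c1)C(=O)N1[C@H](Cc2ccccc2)COC1=O | intermediate
10 | C6-O-TBS ether of 9 | COC(=O)/C(=C/c1ccc(OC)c(OC)c1)[C@H]([C@@H](O[Si](C)(C)C(C)(C)C)c1ccc(OC)c(OC)c1)C(=O)N1[C@H](Cc2ccccc2)COC1=O | intermediate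
11 | methyl (E)-ester with C4H2OH (C5 S, C6 R) | COC(=O)/C(=C/c1ccc(OC)c(OC)c1)[C@@H](CO)[C@@H](O[Si](C)(C)C(C)(C)C)c1ccc(OC)c(OC)c1 | intermediate
12 | (E)-allylic alcohol diol (C5 S, C6 R) | OC/C(=C/c1ccc(OC)c(OC)c1)[C@@H](CO)[C@@H](O[Si](C)(C)C(C)(C)C)c1ccc(OC)c(OC)c1 | intermediate
13 | C1–C2 epoxy alcohol (C1 S, C2 S, C5 S, C6 R; not isolated) | COc1ccc([C@@H]2O[C@]2(CO)[C@@H](CO)[C@@H](O[Si](C)(C)C(C)(C)C)c2ccc(OC)c(OC)c2)cc1OC | intermediate
14 | ring A tetrahydrofuran diol (C1 S, C2 R, C5 S, C6 R) | COc1ccc([C@H]2OC[C@@H]([C@@H](O[Si](C)(C)C(C)(C)C)c3ccc(OC)c(OC)c3)[C@]2(O)CO)cc1OC | intermediate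
15 | C8 p-toluenesulfonate of 14 | COc1ccc([C@H]2OC[C@@H]([C@@H](O[Si](C)(C)C(C)(C)C)c3ccc(OC)c(OC)c3)[C@]2(O)COS(=O)(=O)c4ccc(C)cc4)cc1OC | intermediate
16 | spiro C1–C8 epoxide, C6-O-TBS | COc1ccc([C@H]2OC[C@@H]([C@@H](O[Si](C)(C)C(C)(C)C)c3ccc(OC)c(OC)c3)[C@]24CO4)cc1OC | intermediate
17 | spiro-epoxy alcohol | COc1ccc([C@H]2OC[C@@H]([C@@H](O)c3ccc(OC)c(OC)c3)[C@]24CO4)cc1OC | intermediate
18 | (2R,3R,4S)-2-(3,4-dimethoxyphenyl)-4-[(R)-hydroxy(3,4-dimethoxyphenyl)methyl]-3-(iodomethyl)tetrahydrofuran-3-ol (geometry at C1 unchanged, descriptor changed by iodine; not isolated) | COc1ccc([C@H]2OC[C@@H]([C@@H](O)c3ccc(OC)c(OC)c3)[C@]2(O)CI)cc1OC | intermediate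
19 | (1S,2R,5S,6R)-2,6-bis(3,4-dimethoxyphenyl)-3,7-dioxabicyclo[3.3.0]octan-1-ol, trans-fused (CNP0422369.8) | COc1ccc([C@H]2OC[C@H]3[C@H](c4ccc(OC)c(OC)c4)OC[C@]23O)cc1OC | target

**Step count**

Total step count: 11. Longest linear sequence: 11 steps (1 and 2 to 19).

**Steps most likely to fail**

**Step 11.**
- What may go wrong: reclosure of the iodohydrin alkoxide to the oxirane may outrun the etherification, which pays both a neopentyl and a trans-fusion penalty. Slow drains could then consume the material: semipinacol ring expansion by migration of C2 or C5 to C8, Li+-induced rearrangement of the oxirane, or intermolecular opening.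
- Fallback (known chemistry; sets out from 15, returns at 19): the tertiary hydroxyl is blocked so that no oxirane can form, and the sulfonate itself is displaced. Tosylate 15 with SEMCl and iPr2NEt in ClCH2CH2Cl at 50 °C should give the C1-O-[2-(trimethylsilyl)ethoxymethyl] ether F1, an acetal that neither migrates to the C6 oxygen nor leaves under base. Bu4NF in THF at rt then removes only the tert-butyldimethylsilyl group to give the C6 alcohol F2. NaH in THF at high dilution and reflux should effect an ordinary 5-exo-tet Williamson closure on the freely rotating C8–OTs bond and give the protected trans-fused bicycle F3. This is the reaction type by which trans-1,2-disubstituted cyclopentane sulfonates are closed to trans-fused 3-heterobicyclo[3.3.0]octanes. Bu4NF in DMPU with 4 Å MS at 80 °C cleaves the acetal under wholly basic conditions to 19.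

**Step 7.**
- What may go wrong: chelation of titanium by the 1,4-diol may slow or derail the epoxidation. The electron-rich C2–O bond may also ionise before C4–OH arrives, with erosion of the C2 configuration or capture by isopropoxide.
- Fallback (sets out from 12, returns at 14): oxygen is introduced by dihydroxylation instead of epoxidation. OsO4 (cat.) with N-methylmorpholine N-oxide in acetone–H2O should add to the alkene face left open by allylic 1,3-strain, which is the same face, anti to the C6 arm. This gives the C1,C2-syn tetraol F4. Catalytic camphorsulfonic acid in CH2Cl2 at 0 °C should then ionise only the free benzylic C2–OH, which is stabilised by the para methoxy group, and C4–OH closes ring A. The aryl group should settle trans to C8H2OH and 1,3-cis to the C6 arm, which is the configuration of 14.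

**Step 3.**
- What may go wrong: retro-aldol cleavage or C5 epimerisation during the oxidative boron work-up, lactonisation of the C6 oxygen onto the C8 ester, and later sluggish hydride cleavage of the crowded imide.
- Fallback (sets out from 3, returns at 11): the auxiliary and the enolate metal are both changed. Acid 3 is coupled (EDC·HCl, DMAP, CH2Cl2) with purchased (R)-4-benzyl-1,3-thiazolidine-2-thione to give the N-acyl thiazolidinethione F5. Its chlorotitanium enolate (TiCl4, iPr2NEt, N-methylpyrrolidinone, CH2Cl2, −78 °C) should add to 1 in the same syn sense and needs only an aqueous NH4Cl quench, giving the thiazolidinethione aldol F6. TBSOTf and 2,6-lutidine give its silyl ether F7. The much more labile thioimide is then cleaved with NaBH4 in THF–EtOH at 0 °C to 11.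

**Further compounds**

F1 | step 11 | C1-O-SEM ether of tosylate 15 | COc1ccc([C@H]2OC[C@@H]([C@@H](O[Si](C)(C)C(C)(C)C)c3ccc(OC)c(OC)c3)[C@]2(OCOCC[Si](C)(C)C)COS(=O)(=O)c4ccc(C)cc4)cc1OC
F2 | step 11 | C6 alcohol with C1-O-SEM and C8-OTs | COc1ccc([C@H]2OC[C@@H]([C@@H](O)c3ccc(OC)c(OC)c3)[C@]2(OCOCC[Si](C)(C)C)COS(=O)(=O)c4ccc(C)cc4)cc1OC
F3 | step 11 | C1-O-SEM ether of 19 | COc1ccc([C@H]2OC[C@H]3[C@H](c4ccc(OC)c(OC)c4)OC[C@]23OCOCC[Si](C)(C)C)cc1OC
F4 | step 7 | C1,C2-syn tetraol (C1 S, C2 S, C5 S, C6 R), C6-O-TBS | COc1ccc([C@H](O)[C@@](O)(CO)[C@@H](CO)[C@@H](O[Si](C)(C)C(C)(C)C)c2ccc(OC)c(OC)c2)cc1OC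
F5 | step 3 | N-acyl (R)-4-benzylthiazolidine-2-thione of 3 | COC(=O)/C(CC(=O)N1[C@H](Cc2ccccc2)CSC1=S)=C/c1ccc(OC)c(OC)c1
F6 | step 3 | thiazolidinethione syn aldol (C5 R, C6 R) | COC(=O)/C(=C/c1ccc(OC)c(OC)c1)[C@H]([C@@H](O)c1ccc(OC)c(OC)c1)C(=O)N1[C@H](Cc2ccccc2)CSC1=S
F7 | step 3 | C6-O-TBS ether of F6 | COC(=O)/C(=C/c1ccc(OC)c(OC)c1)[C@H]([C@@H](O[Si](C)(C)C(C)(C)C)c1ccc(OC)c(OC)c1)C(=O)N1[C@H](Cc2ccccc2)CSC1=S
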